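**Retrosynthetic overview**
- The only ring, the cyclopentene, is formed in the last step by cycloisomerisation of an acyclic C20 bis-enal of the udoteal type. The C2–C6 bond is made by a dienamine/enal oxa-Diels–Alder cascade that sets both stereocentres.
- The bis-enal comes from C6=C7 bond formation: acetal Mukaiyama aldol addition, then loss of methanol, between a C7 enal acetal (C1–C6 and C20) and a C13 aldehyde enol silane (C7–C19).
- The enal acetal comes from an α-acetoxy ketone (Negishi acylation of acetoxyacetyl chloride) by two-carbon formylolefination.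
- The enol silane comes from geranyl bromide and a metallated allyl silyl ether (γ-alkylation).

Assumption: compounds 1 and 9 are bought as catalogue items; the C2=C3 geometry of 11 and 13 is immaterial because the dienamine erases it.

Numbering in the Why lines (biogenetic): C1 = ring CHO carbon, C2/C3 = ring alkene carbons (C3 carries C20H2OAc), C4/C5 = ring CH2, C6 = ring stereocentre, C7 = side-chain stereocentre, C19 = side-chain CHO carbon.

**Step 1**
Reactants: 1 allyloxy-tert-butyldimethylsilane; 2 geranyl bromide
Product: 4 enol silane tert-butyl{[(1Z,5E)-6,10-dimethylundeca-1,5,9-trien-1-yl]oxy}dimethylsilane, via lithiated allyl silyl ether 3 (not isolated)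
Conditions: 1, s-BuLi, THF/HMPA, –78 °C; then 2, –78 °C; cold NaHCO3 work-up
Reagents that add atoms: none
Why: s-BuLi removes an allylic proton to give a lithium-chelated (Z)-oxyallyl anion that is alkylated at its γ-carbon by the primary allylic bromide in an SN2 reaction (allyloxysilane homoenolate alkylation), which gives the aldehyde enol silane directly with (Z)-enol ether geometry and leaves the (E)-alkene of the geranyl unit untouched; no stereocentre is formed.

**Step 2**
Reactants: 5 bromo acetal 3-bromo-1,1-dimethoxypropane; 6 acetoxyacetyl chloride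
Product: 8 keto acetal 5,5-dimethoxy-2-oxopentyl acetate, via (3,3-dimethoxypropyl)zinc bromide 7 (not isolated)
Conditions: 5, Zn dust, LiCl, THF, 50 °C; then 6, Pd(PPh3)4 (3 mol%), THF, 0 °C to rt
Reagents that add atoms: none
Why: LiCl-promoted zinc insertion gives an alkylzinc bromide that tolerates the acetal and is acylated by the acid chloride under palladium catalysis (Negishi acylation) without touching the acetate; no stereocentre is formed.

**Step 3**
Reactants: 8 keto acetal 5,5-dimethoxy-2-oxopentyl acetate; 9 diethyl [(E)-2-(cyclohexylamino)ethenyl]phosphonate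
Product: 11 enal acetal 2-(3,3-dimethoxypropyl)-4-oxobut-2-en-1-yl acetate (E/Z mixture), via azadiene 10 (not isolated)
Conditions: 9, NaH, THF, 0 °C; 8, 0 °C to rt; then AcOH/NaOAc buffer (pH 4.5), THF/H2O, 0 °C
Reagents that add atoms: water, O
Why: The sodium salt of the phosphonate enamine olefinates the activated α-acetoxy ketone (Horner–Wadsworth–Emmons formylolefination) to an azadiene that cannot be olefinated a second time, and buffered hydrolysis frees the enal while the dimethyl acetal survives; the E/Z ratio at the new alkene does not matter.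

**Step 4**
Reactants: 11 enal acetal 2-(3,3-dimethoxypropyl)-4-oxobut-2-en-1-yl acetate; 4 enol silane tert-butyl{[(1Z,5E)-6,10-dimethylundeca-1,5,9-trien-1-yl]oxy}dimethylsilane
Product: 13 bis-enal (6E,10E)-3-(acetoxymethyl)-7-formyl-11,15-dimethylhexadeca-2,6,10,14-tetraenal (2E/2Z mixture), via β-methoxy aldehyde 12 (not isolated)
Conditions: TMSOTf (10 mol%), CH2Cl2, –78 to –40 °C; then TsOH·H2O (20 mol%), CH2Cl2, 0 °C to rt
Reagents that add atoms: none
Why: TMSOTf ionises the dimethyl acetal to an oxocarbenium ion that is trapped by the enol silane (Mukaiyama aldol addition to an acetal) while the conjugated aldehyde, the acetate and the trisubstituted alkenes stay inert, and acid-catalysed loss of methanol through the enol gives the more stable (E)-2-alkyl enal without a base that would start a racemic cyclisation; the two transient stereocentres of 12 are destroyed.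

**Step 5**
Reactants: 13 bis-enal (6E,10E)-3-(acetoxymethyl)-7-formyl-11,15-dimethylhexadeca-2,6,10,14-tetraenal
Product: 16 target {(3S)-2-formyl-3-[(2R,5E)-6,10-dimethyl-1-oxoundeca-5,9-dien-2-yl]cyclopent-1-en-1-yl}methyl acetate, via dienamine 14 (not isolated), via bicyclic aminal 15 (not isolated)
Conditions: (R)-2-[diphenyl(trimethylsilyloxy)methyl]pyrrolidine (20 mol%), PhCO2H (20 mol%), toluene, 0 °C to rt
Reagents that add atoms: none
Why: Proposed new method: the amine condenses only with the unbranched C1 enal (the α-branched C19 enal is too hindered) to give dienamine 14, the nitrogen analogue of the 1,4-dioxygenated diene of udoteal, whose C1=C2 bond adds through its Re face (the face not shielded by the CPh2OSiMe3 group) to the s-cis 2-alkyl enal C6=C7–C19=O in an endo intramolecular inverse-electron-demand oxa-Diels–Alder reaction that sets C6 as (R) and gives the cis-fused iridoid-type aminal 15; benzoic acid then protonates the cyclic enol ether at C7 on the convex face (syn to H-6), which sets C7 as (R), nitrogen-assisted ring opening frees the C19 aldehyde, and loss of H-2, reprotonation at C20 and hydrolysis return the catalyst and the conjugated enal; the closest known reaction types are the amine-catalysed Rauhut–Currier-type cyclisation of tethered bis-enals through dienamines and the enamine/2-alkyl-enal hetero-Diels–Alder route to nepetalactol-type aminals.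

**Compound list**
1 | allyloxy-tert-butyldimethylsilane | C=CCO[Si](C)(C)C(C)(C)C | starting material
2 | geranyl bromide, (2E)-1-bromo-3,7-dimethylocta-2,6-diene | CC(C)=CCC/C(C)=C/CBr | starting material
3 | 1-(tert-butyldimethylsilyloxy)allyllithium (lithiated 1) | [Li]C(C=C)O[Si](C)(C)C(C)(C)C | intermediate (not isolated)
4 | tert-butyl{[(1Z,5E)-6,10-dimethylundeca-1,5,9-trien-1-yl]oxy}dimethylsilane | CC(C)(C)[Si](C)(C)O/C=C\CC/C=C(\C)CCC=C(C)C | intermediate
5 | 3-bromo-1,1-dimethoxypropane | COC(CCBr)OC | starting material
6 | acetoxyacetyl chloride | CC(=O)OCC(Cl)=O | starting material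
7 | (3,3-dimethoxypropyl)zinc bromide | COC(CC[Zn]Br)OC | intermediate (not isolated)
8 | 5,5-dimethoxy-2-oxopentyl acetate | CC(=O)OCC(=O)CCC(OC)OC | intermediate
9 | diethyl [(E)-2-(cyclohexylamino)ethenyl]phosphonate | CCOP(=O)(OCC)/C=C/NC1CCCCC1 | starting material
10 | 4-(cyclohexylimino)-2-(3,3-dimethoxypropyl)but-2-en-1-yl acetate (azadiene, E/Z mixture) | CC(=O)OCC(CCC(OC)OC)=CC=NC1CCCCC1 | intermediate (not isolated)
11 | 2-(3,3-dimethoxypropyl)-4-oxobut-2-en-1-yl acetate (E/Z mixture) | CC(=O)OCC(CCC(OC)OC)=CC=O | intermediate
12 | (10E)-3-(acetoxymethyl)-7-formyl-6-methoxy-11,15-dimethylhexadeca-2,10,14-trienal (diastereomer mixture) | CC(=O)OCC(=CC=O)CCC(OC)C(C=O)CC/C=C(\C)CCC=C(C)C | intermediate (not isolated)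
13 | (6E,10E)-3-(acetoxymethyl)-7-formyl-11,15-dimethylhexadeca-2,6,10,14-tetraenal (2E/2Z mixture) | CC(=O)OCC(=CC=O)CC/C=C(/C=O)CC/C=C(\C)CCC=C(C)C | intermediate
14 | dienamine of 13 at C1 with the (R)-amine catalyst (1-amino-4-acetoxy diene) | CC(=O)OC=C(/C=C/N1CCC[C@@H]1C(c1ccccc1)(c1ccccc1)O[Si](C)(C)C)CC/C=C(/C=O)CC/C=C(\C)CCC=C(C)C | intermediate (not isolated)
15 | cis-fused cyclopenta[c]pyran N,O-acetal (hetero-Diels–Alder adduct; H-2 and H-6 cis, amine on the convex face) | CC(=O)OC=C1CC[C@H]2C(CC/C=C(\C)CCC=C(C)C)=CO[C@H](N3CCC[C@@H]3C(c3ccccc3)(c3ccccc3)O[Si](C)(C)C)[C@@H]12 | intermediate (not isolated)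
16 | {(3S)-2-formyl-3-[(2R,5E)-6,10-dimethyl-1-oxoundeca-5,9-dien-2-yl]cyclopent-1-en-1-yl}methyl acetate | CC(=O)OCC1=C(C=O)[C@H]([C@H](C=O)CC/C=C(\C)CCC=C(C)C)CC1 | target

**Summary**
Total step count: 5. Longest linear sequence: 4 (steps 2, 3, 4, 5); step 1 is a one-step side branch that joins in step 4.

**Steps most likely to fail**

Step 5. The stereochemical outcome rests on the endo cycloaddition path. An open anti-Michael path would reverse the sense at C6 for this catalyst enantiomer and loosen control at C7. Attack through C20 instead of C2, and partial C7 epimer formation, are further risks. Fallback: from 13, condense with one equivalent of (R)-2-(diphenylmethyl)pyrrolidine (toluene, 4 Å molecular sieves, no acid, rt) and stop at the cycloaddition stage. The cis-fused bicyclic aminal F1 is then an isolable auxiliary-bound compound that can be freed from minor stereoisomers by chromatography on basic alumina. In a separate operation, wet benzoic acid in toluene at 0 °C protonates it on the convex face and opens it; alkene migration and hydrolysis then return to 16 and release the amine for reuse.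

Step 4. The Lewis acid may engage the free C1 enal, or the elimination may be incomplete. Fallback: set out from 2 and 8 and keep C19 masked until after the olefination. Allyl ethyl ether is lithiated (s-BuLi, THF, –65 °C) and alkylated with 2 to give the ethyl enol ether F2. Its BF3·OEt2-catalysed condensation with the acetal of 8 (CH2Cl2, –40 °C) gives the β-methoxy mixed acetal ketone F3. Olefination of the ketone with 9/NaH gives the azadiene F4. AcOH/NaOAc/H2O at 80 °C then hydrolyses imine and acetal and eliminates methanol, returning to 13.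

Step 1. Risks are α- instead of γ-alkylation, silyl migration in the anion, and loss of the enol silane on isolation. Fallback: from 2, Li2CuCl4-catalysed coupling with [2-(1,3-dioxolan-2-yl)ethyl]magnesium bromide (THF, –20 °C) gives the dioxolane F5. AcOH/H2O at 60 °C gives the aldehyde F6. TBSOTf/Et3N (CH2Cl2, 0 °C) returns to 4 as a Z/E enol silane mixture, both isomers of which converge in step 4.

**Further compounds**
F1 | step 5 | cis-fused cyclopenta[c]pyran N,O-acetal of 13 with (R)-2-(diphenylmethyl)pyrrolidine | CC(=O)OC=C1CC[C@H]2C(CC/C=C(\C)CCC=C(C)C)=CO[C@H](N3CCC[C@@H]3C(c3ccccc3)c3ccccc3)[C@@H]12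
F2 | step 4 | (1Z,5E)-1-ethoxy-6,10-dimethylundeca-1,5,9-triene | CCO/C=C\CC/C=C(\C)CCC=C(C)C
F3 | step 4 | (9E)-6-[ethoxy(methoxy)methyl]-5-methoxy-10,14-dimethyl-2-oxopentadeca-9,13-dien-1-yl acetate (diastereomer mixture) | CC(=O)OCC(=O)CCC(OC)C(C(OC)OCC)CC/C=C(\C)CCC=C(C)C
F4 | step 4 | N-cyclohexyl azadiene from olefination of F3 (E/Z mixture) | CC(=O)OCC(CCC(OC)C(C(OC)OCC)CC/C=C(\C)CCC=C(C)C)=CC=NC1CCCCC1
F5 | step 1 | 2-[(4E)-5,9-dimethyldeca-4,8-dien-1-yl]-1,3-dioxolane | CC(C)=CCC/C(C)=C/CCCC1OCCO1
F6 | step 1 | (5E)-6,10-dimethylundeca-5,9-dienal | CC(C)=CCC/C(C)=C/CCCC=O
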